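**Retrosynthetic overview**
1. Last bond: oxolane C2–aryl, from the arylzinc of the complete bromo side-chain alcohol (fragment B) and the oxocarbenium ion of a 2-sulfonyl oxolane (fragment A). This sets C2 cis to the C3 methyl and trans to the C5 aryl.
2. Fragment A ⇐ lactol ⇐ (3R,4R,5S)-5-aryl-3,4-dimethyl-γ-butyrolactone. The key disconnection is its C4–C5 bond: the β-carbon of tiglic aldehyde, turned into a homoenolate by a chiral carbene, adds to the carbonyl carbon of veratraldehyde, and acyl transfer closes the ring in the same step.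
3. Fragment B ⇐ α-aryloxy ketone (threo-selective reduction) ⇐ Weinreb amide + aryl Grignard ⇐ Mitsunobu inversion of the (S)-lactic Weinreb amide with 4-bromo-2-methoxyphenol.
4. Ring order: only one ring is built, the five-membered oxygen ring, as the lactone in step 1. It is kept to the end, and all benzene rings are bought.

The enantiomer of the triazolium precatalyst is chosen to give the (4R,5S) lactone series; the sense of induction must be established on the first run.

**Route**

Step 1
Reactants: 1 3,4-dimethoxybenzaldehyde (veratraldehyde); 2 (E)-2-methylbut-2-enal (tiglic aldehyde)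
Product: 4 (3R,4R,5S)-5-(3,4-dimethoxyphenyl)-3,4-dimethyloxolan-2-one, via (3S)-epimeric all-cis lactone 3 (not isolated)
Conditions: 2 (2 equiv), cis-2-mesityl-5a,10b-dihydro-4H,6H-indeno[2,1-b][1,2,4]triazolo[4,3-d][1,4]oxazin-2-ium chloride (15 mol %, the enantiomer that gives the (4R,5S) lactone), DBU (20 mol %), Ti(OiPr)4 (20 mol %), 4 Å MS, THF, 40 °C; then DBU (1 equiv), 65 °C
Reagents that add atoms: none
Why: Proposed new method: the carbene adds to the aldehyde of 2 to give an extended Breslow intermediate whose β-carbon (a homoenolate, reversed polarity) attacks the Ti(OiPr)4-activated carbonyl carbon of 1 on the face left open by the indane wall of the catalyst, which sets C4 (R) and C5 (S) cis to each other; α-protonation then gives the acyl azolium, which lactonises and releases the carbene, and DBU equilibrates C3 to the more stable 3,4-trans (3R) epimer; the closest known reaction is the carbene-catalysed homoenolate annulation of enals with aryl aldehydes to cis-γ-butyrolactones and its Lewis-acid co-catalysed enantioselective variants.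

Step 2
Reactants: 4 (3R,4R,5S)-5-(3,4-dimethoxyphenyl)-3,4-dimethyloxolan-2-one
Product: 5 (3R,4R,5S)-5-(3,4-dimethoxyphenyl)-3,4-dimethyloxolan-2-ol (anomer mixture)
Conditions: i-Bu2AlH (1.1 equiv), CH2Cl2, −78 °C; aq. KNaC4H4O6
Reagents that add atoms: none
Why: Partial lactone reduction stops at the aluminium lactolate at −78 °C; no ring stereocentre is touched and the new anomeric centre is inconsequential.

Step 3
Reactants: 5 (3R,4R,5S)-5-(3,4-dimethoxyphenyl)-3,4-dimethyloxolan-2-ol
Product: 6 (3R,4R,5S)-2-(benzenesulfonyl)-5-(3,4-dimethoxyphenyl)-3,4-dimethyloxolane (C2 epimer mixture)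
Conditions: PhSO2H (2 equiv), CaCl2, CH2Cl2, 23 °C
Reagents that add atoms: benzenesulfinic acid, O=S(O)c1ccccc1
Why: Acid-mediated exchange of the anomeric hydroxyl for sulfinate through the oxocarbenium ion (2-sulfonyl cyclic ether formation), with CaCl2 binding the water; the C2 mixture is irrelevant because this centre is ionised again in step 8.

Step 4
Reactants: 7 ethyl (S)-lactate
Product: 8 (2S)-2-hydroxy-N-methoxy-N-methylpropanamide
Conditions: MeNH(OMe)·HCl (1.6 equiv), i-PrMgCl (4.2 equiv), THF, −20 → 0 °C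
Reagents that add atoms: N,O-dimethylhydroxylamine hydrochloride, CNOC.Cl
Why: Weinreb amide formation by aminolysis of the ester with the chloromagnesium amide made in the flask; the stereocentre is not involved.

Step 5
Reactants: 8 (2S)-2-hydroxy-N-methoxy-N-methylpropanamide; 9 4-bromo-2-methoxyphenol
Product: 10 (2R)-2-(4-bromo-2-methoxyphenoxy)-N-methoxy-N-methylpropanamide
Conditions: PPh3 (1.3 equiv), DIAD (1.3 equiv), THF, 0 → 23 °C
Reagents that add atoms: none
Why: Mitsunobu etherification of an α-carbonyl secondary alcohol with a phenol is an SN2 process with clean inversion, so (S) becomes (R), the configuration needed at the ether carbon.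

Step 6
Reactants: 10 (2R)-2-(4-bromo-2-methoxyphenoxy)-N-methoxy-N-methylpropanamide; 11 (3,4-dimethoxyphenyl)magnesium bromide
Product: 12 (2R)-2-(4-bromo-2-methoxyphenoxy)-1-(3,4-dimethoxyphenyl)propan-1-one
Conditions: 11 (1.5 equiv, 0.5 M in THF), THF, −20 → 0 °C; cold aq. NH4Cl
Reagents that add atoms: none
Why: Weinreb ketone synthesis: the chelated tetrahedral adduct prevents over-addition and protects the α-stereocentre from enolisation until the cold quench, and the aryl bromide is inert to the Grignard reagent.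

Step 7
Reactants: 12 (2R)-2-(4-bromo-2-methoxyphenoxy)-1-(3,4-dimethoxyphenyl)propan-1-one
Product: 13 (1R,2R)-2-(4-bromo-2-methoxyphenoxy)-1-(3,4-dimethoxyphenyl)propan-1-ol
Conditions: (R)-tetrahydro-1-methyl-3,3-diphenyl-1H,3H-pyrrolo[1,2-c][1,3,2]oxazaborole ((R)-Me-CBS, 0.2 equiv), BH3·SMe2 (0.7 equiv), THF, −20 °C; MeOH
Reagents that add atoms: none
Why: Corey–Bakshi–Shibata reduction: with the aryl group as the large substituent the (R)-catalyst delivers hydride to the face that gives C1 (R), and this matches the Felkin–Anh (polar, non-chelated) preference of the α-aryloxy ketone, so the threo (1R,2R) alcohol results.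

Step 8
Reactants: 13 (1R,2R)-2-(4-bromo-2-methoxyphenoxy)-1-(3,4-dimethoxyphenyl)propan-1-ol; 6 (3R,4R,5S)-2-(benzenesulfonyl)-5-(3,4-dimethoxyphenyl)-3,4-dimethyloxolane
Product: 16 (1R,2R)-1-(3,4-dimethoxyphenyl)-2-{4-[(2S,3R,4R,5S)-5-(3,4-dimethoxyphenyl)-3,4-dimethyloxolan-2-yl]-2-methoxyphenoxy}propan-1-ol, via dilithio aryl alkoxide 14 (not isolated), via arylzinc bromide lithium alkoxide 15 (not isolated)
Conditions: 13 (2.2 equiv), n-BuLi (2.0 equiv per 13), THF, −78 °C; ZnBr2 (1.2 equiv per 13), −78 → 0 °C; then 6 (1 equiv), THF, 23 °C; aq. NH4Cl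
Reagents that add atoms: none
Why: Deprotonation and Br/Li exchange followed by transmetalation give an arylzinc that tolerates the alkoxide; the zinc halide ionises the sulfone to the oxocarbenium ion and the aryl group is delivered by inside attack to the face opposite the C4 methyl and C5 aryl groups, that is cis to the C3 methyl, setting C2 (S) (organozinc substitution of a 2-sulfonyl cyclic ether).

**Compound list**

1 | 3,4-dimethoxybenzaldehyde (veratraldehyde) | COc1ccc(C=O)cc1OC | starting material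
2 | (E)-2-methylbut-2-enal (tiglic aldehyde) | C/C=C(\C)C=O | starting material
3 | (3S,4R,5S)-5-(3,4-dimethoxyphenyl)-3,4-dimethyloxolan-2-one (all-cis C3 epimer of 4) | O=C1O[C@H](c2ccc(OC)c(OC)c2)[C@H](C)[C@@H]1C | intermediate
4 | (3R,4R,5S)-5-(3,4-dimethoxyphenyl)-3,4-dimethyloxolan-2-one (3,4-trans, 4,5-cis) | O=C1O[C@H](c2ccc(OC)c(OC)c2)[C@H](C)[C@H]1C | intermediate
5 | (3R,4R,5S)-5-(3,4-dimethoxyphenyl)-3,4-dimethyloxolan-2-ol (anomer mixture) | OC1O[C@H](c2ccc(OC)c(OC)c2)[C@H](C)[C@H]1C | intermediate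
6 | (3R,4R,5S)-2-(benzenesulfonyl)-5-(3,4-dimethoxyphenyl)-3,4-dimethyloxolane (C2 epimer mixture) | O=S(=O)(c1ccccc1)C1O[C@H](c2ccc(OC)c(OC)c2)[C@H](C)[C@H]1C | intermediate
7 | ethyl (S)-lactate | CCOC(=O)[C@H](C)O | starting material
8 | (2S)-2-hydroxy-N-methoxy-N-methylpropanamide | CON(C)C(=O)[C@H](C)O | intermediate
9 | 4-bromo-2-methoxyphenol | COc1cc(Br)ccc1O | starting material
10 | (2R)-2-(4-bromo-2-methoxyphenoxy)-N-methoxy-N-methylpropanamide | CON(C)C(=O)[C@@H](C)Oc1ccc(Br)cc1OC | intermediate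
11 | (3,4-dimethoxyphenyl)magnesium bromide (0.5 M in THF) | COc1ccc([Mg]Br)cc1OC | starting material
12 | (2R)-2-(4-bromo-2-methoxyphenoxy)-1-(3,4-dimethoxyphenyl)propan-1-one | COc1ccc(C(=O)[C@@H](C)Oc2ccc(Br)cc2OC)cc1OC | intermediate
13 | (1R,2R)-2-(4-bromo-2-methoxyphenoxy)-1-(3,4-dimethoxyphenyl)propan-1-ol (threo) | COc1ccc([C@@H](O)[C@@H](C)Oc2ccc(Br)cc2OC)cc1OC | intermediate
14 | lithium (1R,2R)-1-(3,4-dimethoxyphenyl)-2-(4-lithio-2-methoxyphenoxy)propan-1-olate | COc1ccc([C@@H](O[Li])[C@@H](C)Oc2ccc([Li])cc2OC)cc1OC | intermediate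
15 | lithium (1R,2R)-2-[4-(bromozincio)-2-methoxyphenoxy]-1-(3,4-dimethoxyphenyl)propan-1-olate | COc1ccc([C@@H](O[Li])[C@@H](C)Oc2ccc([Zn]Br)cc2OC)cc1OC | intermediate
16 | (1R,2R)-1-(3,4-dimethoxyphenyl)-2-{4-[(2S,3R,4R,5S)-5-(3,4-dimethoxyphenyl)-3,4-dimethyloxolan-2-yl]-2-methoxyphenoxy}propan-1-ol | COc1ccc([C@@H](O)[C@@H](C)Oc2ccc([C@H]3O[C@H](c4ccc(OC)c(OC)c4)[C@H](C)[C@H]3C)cc2OC)cc1OC | target

**Step count and risks**

Total steps: 8. Longest linear sequence: 5 (steps 4 to 8, from 7).

Steps most likely to fail: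

Risk 1, step 1. An α,β-dialkyl enal is a slow homoenolate precursor, the electron-rich aldehyde 1 is a weak electrophile, and high enantioselectivity with a simple aryl aldehyde is not established. If yield or ee stays low after recrystallisation of 4, the fallback sets out from 1 and comes back to the route at 4, replacing carbene catalysis by reagent-controlled crotylation. Compound 1 is treated with (−)-(Z)-crotyldiisopinocampheylborane from (+)-α-pinene at −78 °C, followed by NaOH/H2O2, to give the syn alcohol (1S,2R)-1-(3,4-dimethoxyphenyl)-2-methylbut-3-en-1-ol F1. Hydroboration with 9-BBN and oxidation give (1S,2R)-1-(3,4-dimethoxyphenyl)-2-methylbutane-1,4-diol F2. TEMPO/PhI(OAc)2 oxidises the primary alcohol through the lactol to (4R,5S)-5-(3,4-dimethoxyphenyl)-4-methyloxolan-2-one F3. LiN(SiMe3)2 and MeI at −78 °C then methylate anti to the 4-methyl group to give 4.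

Risk 2, step 8. The doubly metalated nucleophile may be poorly soluble or may form the zinc reagent incompletely, and the coupling uses it in excess. The fallback sets out from 13 and comes back to the route at 16, using a protected, singly metalated nucleophile. Et3SiCl and imidazole in DMF give [(1R,2R)-2-(4-bromo-2-methoxyphenoxy)-1-(3,4-dimethoxyphenyl)propoxy]triethylsilane F4. n-BuLi (1 equiv, THF, −78 °C) gives the aryllithium [(1R,2R)-1-(3,4-dimethoxyphenyl)-2-(4-lithio-2-methoxyphenoxy)propoxy]triethylsilane F5, and ZnBr2 turns it into the arylzinc bromide [(1R,2R)-2-[4-(bromozincio)-2-methoxyphenoxy]-1-(3,4-dimethoxyphenyl)propoxy]triethylsilane F6. Coupling with 6 at 23 °C gives the triethylsilyl ether of the target, [(1R,2R)-1-(3,4-dimethoxyphenyl)-2-{4-[(2S,3R,4R,5S)-5-(3,4-dimethoxyphenyl)-3,4-dimethyloxolan-2-yl]-2-methoxyphenoxy}propoxy]triethylsilane F7, and n-Bu4NF in THF at 0 °C frees 16.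

Risk 3, step 7. The threo/erythro ratio depends on the catalyst and the Felkin preference both pointing the same way, and the α-aryloxy ketone 12 can epimerise. The fallback sets out from 10 and comes back to the route at 13, setting the carbinol centre by C–C bond formation under chelation control instead of hydride delivery. i-Bu2AlH in CH2Cl2 at −78 °C reduces the Weinreb amide to (2R)-2-(4-bromo-2-methoxyphenoxy)propanal F8. This aldehyde is precomplexed with MgBr2·OEt2 in CH2Cl2 at −78 °C and treated with 11; Cram-chelate addition, with the aryl group entering past the hydrogen, gives the same threo alcohol 13.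

**Further compounds**

F1 | step 1 | (1S,2R)-1-(3,4-dimethoxyphenyl)-2-methylbut-3-en-1-ol | O[C@H](c1ccc(OC)c(OC)c1)[C@H](C)C=C
F2 | step 1 | (1S,2R)-1-(3,4-dimethoxyphenyl)-2-methylbutane-1,4-diol | O[C@H](c1ccc(OC)c(OC)c1)[C@H](C)CCO
F3 | step 1 | (4R,5S)-5-(3,4-dimethoxyphenyl)-4-methyloxolan-2-one | O=C1O[C@H](c2ccc(OC)c(OC)c2)[C@H](C)C1
F4 | step 8 | [(1R,2R)-2-(4-bromo-2-methoxyphenoxy)-1-(3,4-dimethoxyphenyl)propoxy]triethylsilane | COc1ccc([C@@H](O[Si](CC)(CC)CC)[C@@H](C)Oc2ccc(Br)cc2OC)cc1OC
F5 | step 8 | [(1R,2R)-1-(3,4-dimethoxyphenyl)-2-(4-lithio-2-methoxyphenoxy)propoxy]triethylsilane | COc1ccc([C@@H](O[Si](CC)(CC)CC)[C@@H](C)Oc2ccc([Li])cc2OC)cc1OC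
F6 | step 8 | [(1R,2R)-2-[4-(bromozincio)-2-methoxyphenoxy]-1-(3,4-dimethoxyphenyl)propoxy]triethylsilane | COc1ccc([C@@H](O[Si](CC)(CC)CC)[C@@H](C)Oc2ccc([Zn]Br)cc2OC)cc1OC
F7 | step 8 | [(1R,2R)-1-(3,4-dimethoxyphenyl)-2-{4-[(2S,3R,4R,5S)-5-(3,4-dimethoxyphenyl)-3,4-dimethyloxolan-2-yl]-2-methoxyphenoxy}propoxy]triethylsilane | COc1ccc([C@@H](O[Si](CC)(CC)CC)[C@@H](C)Oc2ccc([C@H]3O[C@H](c4ccc(OC)c(OC)c4)[C@H](C)[C@H]3C)cc2OC)cc1OC
F8 | step 7 | (2R)-2-(4-bromo-2-methoxyphenoxy)propanal | O=C[C@@H](C)Oc1ccc(Br)cc1OC
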